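These flasks take days over their target, so read the runs for what the wait costs.

| flask | substrate | reagent | free catalyst | remark | time |
|---|---|---|---|---|---|
| north | 0.016 M | 0.029 M | 1.6 mM | run made earlier |  |
| south-west | 0.016 M | 0.041 M | 1.6 mM | run made earlier |  |
| north-east | 0.012 M | 0.0288 M | 1.6 mM | run made earlier |  |
| delta | 0.0050 M | 0.0200 M | 1.6 mM |  | 6.0 d |
| eta | 0.016 M | 0.0288 M | 1.6 mM |  | 6.0 d |

| run | time / d | target / % | substrate / % |
|---|---|---|---|
| north | 1.04 | 23.6 | 29.6 |
| north | 2.08 | 40.9 | 22.8 |
| north | 3.00 | 53.2 | 18.2 |
| north | 4.00 | 63.7 | 13.3 |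
| north | 5.00 | 70.3 | 10.8 |
| north | 6.00 | 70.7 | 8.5 |
| south-west | 0.500 | 11.3 | 34.5 |
| south-west | 0.833 | 19.2 | 31.1 |
| south-west | 1.25 | 27.3 | 29.1 |
| south-west | 2.00 | 40.0 | 23.1 |
| south-west | 4.00 | 65.3 | 12.6 |
| south-west | 6.00 | 74.0 | 7.4 |
| north-east | 0.500 | 12.8 | 33.5 |
| north-east | 1.67 | 35.5 | 24.6 |
| north-east | 3.00 | 54.6 | 17.1 |
| north-east | 4.00 | 65.2 | 13.1 |
| north-east | 6.00 | 79.9 | 8.0 |

(readings scatter by 0.5 percentage points)

1. the winner by amount of target, in percent of the substrate charged; "neither" if no more than 2 percentage points parts them (delta / eta / neither)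
2. how much target is there at the end, in percent of the substrate charged: delta
3. how much target is there at the end, in percent of the substrate charged: eta



Turn the question round: if the two flasks were to draw level, a limit like eta's would have to hold delta down to eta's percentage, so first ask what eta's limit may be. The north run, nearly eta's recipe, reads 70.3 % and then 70.7 %, which is 0.0113 M of target from 0.029 M of reagent. My reckoning supposes that reagent wears away against itself, at second order, and that what survives is the most target that flask can make. That rate integrates in closed form: the reciprocal of this reagent budget equals the reciprocal of the reagent charge plus a wear, 53.9 M⁻¹ at 6.0 d by the north run. The south-west run gives 60.1 M⁻¹, close but not equal.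

Taking that north wear as it stands, eta's budget is 0.0113 M, or 70.5 % of its substrate. To be held level with that, delta would need a budget of 0.00353 M, but the same reckoning gives it 0.00962 M, a factor of 2.73 larger. So I read delta from the north-east run, which has eta's reagent charge and whose target of 0.00959 M stayed under eta's budget, and expect near 79.9 %.

The forecast names delta, with 79.5 % for delta and 71.5 % for eta, judging that “target is probably capped or lost at high concentration”.

The flasks give 81.2 % in delta and 71.0 % in eta, so delta wins.

    substrate + free catalyst → catalyst intermediate A (k = 0.320 M⁻¹ min⁻¹)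
    catalyst intermediate B ⇌ released group + catalyst intermediate C (K = 0.560 M, k = 0.0230 min⁻¹)
    2 reagent → self-condensation product (k = 0.0140 M⁻¹ min⁻¹)
    catalyst intermediate C → free catalyst + target (k = 0.0220 min⁻¹)
    reagent + catalyst intermediate A ⇌ catalyst intermediate B (K = 800 M⁻¹, k = 50.0 M⁻¹ min⁻¹)
    substrate ⇌ dormant form (K = 1.50, k = 0.00690 min⁻¹)

Eta's limiting reagent stood at 10.0 % of its charge at 3.00 d and 0 % at 6.00 d, with 0.00872 M of self-condensation product and 58.6 % of the catalyst charged as catalyst intermediate A, while delta then still held 10.9 % of its reagent and 98.6 % of its catalyst free. Eta's target of 0.0114 M lies beside its budget of 0.0113 M. Eta's neighbour with 0.027 M of substrate, its reagent at 0 %, has a budget of 41.8 % of that substrate and ends higher, at 51.3 %.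

The data are simulated for an exercise; noise was put on by code.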